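**Retrosynthetic overview**

- The last C–C bond made is the one between the acyl carbon on C3 of the pyridone and the first alkene carbon of the side chain. It is made by Rh-catalysed hydroacylation of terminal trienyne 13 with pyridone-3-carbaldehyde 23, followed by one global deprotection.
- Enabling feature: the free hydroxyl on C4 of the 2-pyridone ring sits next to C3, which carries the acyl carbon (an O4–C4=C3–C(=O) salicyl-type unit, with the C2 lactam carbonyl on the other flank). It chelates Rh and holds the acyl–Rh hydride in a five-membered metallacycle.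
- Trienyne 13: auxiliary-controlled methylation sets the only stereocentre (R); Wittig, vinylogous HWE, redox adjustment and Colvin homologation build the chain.
- Aldehyde 23: no ring is constructed. The pyridone ring comes from 5-bromo-2,4-dichloropyridine (SNAr, N-oxidation, hydrolysis to the N-hydroxy-2-pyridone, SEM capping, Suzuki coupling, debenzylation, C3 formylation); the aryl ring comes from a boronic acid.

Key step: step 16

Remark: the side-chain stereocentre is read as (R) (CIP order alkenyl > ethyl > methyl > H), which fixes the (R)-configured auxiliary; the exocyclic C=C of 22 is stereolabile and is drawn Z only for definiteness.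

**Route**

Step 1
Reactants: 1 (R)-4-benzyloxazolidin-2-one; 2 butanoyl chloride
Product: 3 (R)-4-benzyl-3-butanoyloxazolidin-2-one
Conditions: n-BuLi, THF, −78 °C; then 2, −78 to 0 °C
Reagents that add atoms: none
Why: N-acylation of the lithiated oxazolidinone with an acid chloride is the standard loading of an Evans auxiliary.

Step 2
Reactants: 3 (R)-4-benzyl-3-butanoyloxazolidin-2-one
Product: 4 (R)-4-benzyl-3-[(R)-2-methylbutanoyl]oxazolidin-2-one
Conditions: NaHMDS, THF, −78 °C; then MeI, −78 °C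
Reagents that add atoms: iodomethane (CI)
Why: Evans asymmetric alkylation, in which the chelated (Z)-sodium enolate is methylated on the face opposite the C4 benzyl group, should set the (R) stereocentre; the minor diastereomer should be removable by chromatography.

Step 3
Reactants: 4 (R)-4-benzyl-3-[(R)-2-methylbutanoyl]oxazolidin-2-one
Product: 5 (R)-2-methylbutan-1-ol
Conditions: LiBH4, H2O (1 equiv), Et2O, 0 °C; careful distillation
Reagents that add atoms: none
Why: Reductive cleavage of the N-acyloxazolidinone with LiBH4 should give the primary alcohol and return the auxiliary without touching the α-stereocentre.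

Step 4
Reactants: 5 (R)-2-methylbutan-1-ol; 6 2-(triphenylphosphoranylidene)propanal
Product: 8 (R,E)-2,4-dimethylhex-2-enal, via (R)-2-methylbutanal 7 (not isolated)
Conditions: TPAP (5 mol%), NMO, 4 Å MS, CH2Cl2, 0 °C to rt; filter through silica; then 6, CH2Cl2, 40 °C, sealed
Reagents that add atoms: none
Why: Ley–Griffith oxidation followed directly by Wittig olefination with a stabilised formyl ylide should give the E-trisubstituted enal, the volatile and epimerisable aldehyde being used only in solution.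

Step 5
Reactants: 8 (R,E)-2,4-dimethylhex-2-enal; 9 triethyl (E)-4-phosphonocrotonate
Product: 10 ethyl (2E,4E,6E,8R)-6,8-dimethyldeca-2,4,6-trienoate
Conditions: 9, LiHMDS, THF, −78 °C; then 8, −78 to 0 °C
Reagents that add atoms: none
Why: Vinylogous Horner–Wadsworth–Emmons olefination with a stabilised phosphonate anion should form the new C4=C5 bond E while the E double bond of the reagent is retained.

Step 6
Reactants: 10 ethyl (2E,4E,6E,8R)-6,8-dimethyldeca-2,4,6-trienoate
Product: 11 (2E,4E,6E,8R)-6,8-dimethyldeca-2,4,6-trien-1-ol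
Conditions: DIBAL-H, CH2Cl2, −78 °C; Rochelle salt work-up
Reagents that add atoms: none
Why: DIBAL-H reduces the conjugated ester in a 1,2 sense to the allylic alcohol.

Step 7
Reactants: 11 (2E,4E,6E,8R)-6,8-dimethyldeca-2,4,6-trien-1-ol
Product: 12 (2E,4E,6E,8R)-6,8-dimethyldeca-2,4,6-trienal
Conditions: activated MnO2, CH2Cl2, rt, dark
Reagents that add atoms: none
Why: Chemoselective allylic oxidation with MnO2 under neutral conditions should leave the double-bond geometry intact.

Step 8
Reactants: 12 (2E,4E,6E,8R)-6,8-dimethyldeca-2,4,6-trienal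
Product: 13 (3E,5E,7E,9R)-7,9-dimethylundeca-3,5,7-trien-1-yne
Conditions: TMSCHN2, n-BuLi, THF, −78 °C; then 12, −78 °C to rt; product kept cold, dark, in solution
Reagents that add atoms: (trimethylsilyl)diazomethane (C[Si](C)(C)C=[N+]=[N-])
Why: Colvin rearrangement (addition of lithiated TMS-diazomethane, Peterson elimination, loss of N2 and 1,2-H shift of the alkylidene carbene) should give the terminal alkyne under methanol-free conditions suited to a conjugated aldehyde.

Step 9
Reactants: 14 5-bromo-2,4-dichloropyridine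
Product: 15 4-(benzyloxy)-5-bromo-2-chloropyridine
Conditions: BnOH, NaH, THF, 0 °C to rt
Reagents that add atoms: benzyl alcohol (OCc1ccccc1)
Why: Nucleophilic aromatic substitution by the alkoxide should occur at C4 (para to N, flanked by Br) in preference to C2.

Step 10
Reactants: 15 4-(benzyloxy)-5-bromo-2-chloropyridine
Product: 16 4-(benzyloxy)-5-bromo-2-chloropyridine 1-oxide
Conditions: mCPBA, CHCl3, 50 °C
Reagents that add atoms: 3-chloroperbenzoic acid (OOC(=O)c1cccc(Cl)c1)
Why: Peracid N-oxidation of the pyridine is assisted by the electron-donating 4-alkoxy group.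

Step 11
Reactants: 16 4-(benzyloxy)-5-bromo-2-chloropyridine 1-oxide
Product: 17 4-(benzyloxy)-5-bromo-1-hydroxypyridin-2(1H)-one
Conditions: aq. NaOH, 1,4-dioxane, 80 °C; then HCl to pH 3
Reagents that add atoms: sodium hydroxide ([Na+].[OH-])
Why: SNAr hydrolysis of a 2-chloropyridine N-oxide gives the 1-hydroxy-2-pyridone tautomer, and the anionic product should be deactivated against further substitution at C4.

Step 12
Reactants: 17 4-(benzyloxy)-5-bromo-1-hydroxypyridin-2(1H)-one
Product: 18 4-(benzyloxy)-5-bromo-1-{[2-(trimethylsilyl)ethoxy]methoxy}pyridin-2(1H)-one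
Conditions: SEMCl, iPr2NEt, CH2Cl2, 0 °C to rt
Reagents that add atoms: 2-(trimethylsilyl)ethoxymethyl chloride (C[Si](C)(C)CCOCCl)
Why: O-alkylation of the cyclic hydroxamic acid at the N–O oxygen is the normal course for N-hydroxy-2-pyridones with alkyl halides.

Step 13
Reactants: 18 4-(benzyloxy)-5-bromo-1-{[2-(trimethylsilyl)ethoxy]methoxy}pyridin-2(1H)-one; 19 [4-(tert-butyldimethylsilyloxy)phenyl]boronic acid
Product: 20 4-(benzyloxy)-5-[4-(tert-butyldimethylsilyloxy)phenyl]-1-{[2-(trimethylsilyl)ethoxy]methoxy}pyridin-2(1H)-one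
Conditions: Pd(dppf)Cl2 (5 mol%), K3PO4, 1,4-dioxane/H2O (10:1), 70 °C
Reagents that add atoms: none
Why: Suzuki–Miyaura coupling at the C5 bromide under mild phosphate conditions should spare the aryl silyl ether and the N–O acetal.

Step 14
Reactants: 20 4-(benzyloxy)-5-[4-(tert-butyldimethylsilyloxy)phenyl]-1-{[2-(trimethylsilyl)ethoxy]methoxy}pyridin-2(1H)-one
Product: 21 5-[4-(tert-butyldimethylsilyloxy)phenyl]-4-hydroxy-1-{[2-(trimethylsilyl)ethoxy]methoxy}pyridin-2(1H)-one
Conditions: H2 (1 atm), 10% Pd/C, EtOAc, rt; stopped after one equivalent of H2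
Reagents that add atoms: none
Why: Hydrogenolysis of the benzyl ether frees the 4-hydroxyl, while the silyl ether, the SEM acetal and the N–O bond should survive brief ambient-pressure conditions.

Step 15
Reactants: 21 5-[4-(tert-butyldimethylsilyloxy)phenyl]-4-hydroxy-1-{[2-(trimethylsilyl)ethoxy]methoxy}pyridin-2(1H)-one
Product: 23 5-[4-(tert-butyldimethylsilyloxy)phenyl]-4-hydroxy-2-oxo-1-{[2-(trimethylsilyl)ethoxy]methoxy}-1,2-dihydropyridine-3-carbaldehyde, via aminomethylidene dione 22 (not isolated)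
Conditions: DMF-DMA, toluene, 80 °C; concentrate; then 0.5 M aq. HCl, THF, 0 °C to rt
Reagents that add atoms: N,N-dimethylformamide dimethyl acetal (COC(OC)N(C)C); water (O)
Why: Aminomethylenation of the nucleophilic C3 of a 4-hydroxy-2-pyridone (cyclic 1,3-dicarbonyl reactivity) followed by hydrolysis of the push-pull enaminone should give the 3-formyl-4-hydroxy tautomer.

Step 16
Reactants: 23 5-[4-(tert-butyldimethylsilyloxy)phenyl]-4-hydroxy-2-oxo-1-{[2-(trimethylsilyl)ethoxy]methoxy}-1,2-dihydropyridine-3-carbaldehyde; 13 (3E,5E,7E,9R)-7,9-dimethylundeca-3,5,7-trien-1-yne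
Product: 24 5-[4-(tert-butyldimethylsilyloxy)phenyl]-3-[(2E,4E,6E,8E,10R)-8,10-dimethyldodeca-2,4,6,8-tetraenoyl]-4-hydroxy-1-{[2-(trimethylsilyl)ethoxy]methoxy}pyridin-2(1H)-one
Conditions: [Rh(cod)Cl]2 (5 mol%), dppf (10 mol%), Na2CO3 (20 mol%), toluene, 60 °C, Ar, dark; 13 added slowly to 23 (1.2 equiv)
Reagents that add atoms: none
Why: Proposed new method: after deprotonation the O4 pyridonate binds Rh(I) and steers oxidative addition of the neighbouring formyl C–H, giving a five-membered O,C-chelated acyl–Rh(III) hydride (Rh–O4–C4=C3–C=O) that resists decarbonylation; the terminal alkyne of 13 then inserts syn into Rh–H with Rh on the unsubstituted carbon, and C–C reductive elimination forms the acyl–alkenyl bond. The closest known reaction type is the Rh/diphosphine-catalysed, hydroxyl-chelation-assisted intermolecular hydroacylation of alkynes with salicylaldehydes, here extended to a 3-formyl-4-hydroxy-2-pyridone and a conjugated trienyne. No ring is closed and no stereocentre is created; the new C2=C3 double bond is fixed as E by syn H–Rh addition followed by reductive elimination with retention, and the remote (R) centre is not involved. The step needs linear rather than branched insertion, reaction at the alkyne rather than at the triene, and no oxa-Michael closure of O4 onto the new enone; the unhindered terminal alkyne carbon under a bulky wide-bite-angle diphosphine, the much faster insertion of a terminal alkyne than of internal substituted alkenes, and near-neutral conditions at moderate temperature are expected to secure these. The silyl and SEM caps on the phenol and N–O oxygens leave O4/CHO as the only chelating site.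

Step 17
Reactants: 24 5-[4-(tert-butyldimethylsilyloxy)phenyl]-3-[(2E,4E,6E,8E,10R)-8,10-dimethyldodeca-2,4,6,8-tetraenoyl]-4-hydroxy-1-{[2-(trimethylsilyl)ethoxy]methoxy}pyridin-2(1H)-one
Product: 25 1,4-dihydroxy-5-(4-hydroxyphenyl)-3-[(2E,4E,6E,8E,10R)-8,10-dimethyldodeca-2,4,6,8-tetraenoyl]pyridin-2(1H)-one
Conditions: TBAF (4 equiv), THF, 0 °C to rt, dark; then AcOH
Reagents that add atoms: none
Why: Fluoride should cleave the aryl silyl ether and trigger fragmentation of the N–O SEM acetal (loss of Me3SiF, ethylene and formaldehyde) to stabilised oxyanions, while the ionised 3-acyl-4-hydroxy unit shields the polyenone from conjugate addition.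

**Compound list**

1 | (R)-4-benzyloxazolidin-2-one | O=C1N[C@H](Cc2ccccc2)CO1 | starting material
2 | butanoyl chloride | CCCC(=O)Cl | starting material
3 | (R)-4-benzyl-3-butanoyloxazolidin-2-one | CCCC(=O)N1[C@H](Cc2ccccc2)COC1=O | intermediate
4 | (R)-4-benzyl-3-[(R)-2-methylbutanoyl]oxazolidin-2-one | CC[C@@H](C)C(=O)N1[C@H](Cc2ccccc2)COC1=O | intermediate
5 | (R)-2-methylbutan-1-ol | CC[C@@H](C)CO | intermediate
6 | 2-(triphenylphosphoranylidene)propanal | CC(C=O)=P(c1ccccc1)(c1ccccc1)c1ccccc1 | starting material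
7 | (R)-2-methylbutanal | CC[C@@H](C)C=O | intermediate (not isolated)
8 | (R,E)-2,4-dimethylhex-2-enal | CC[C@@H](C)/C=C(C)/C=O | intermediate
9 | triethyl (E)-4-phosphonocrotonate | CCOC(=O)/C=C/CP(=O)(OCC)OCC | starting material
10 | ethyl (2E,4E,6E,8R)-6,8-dimethyldeca-2,4,6-trienoate | CC[C@@H](C)/C=C(C)/C=C/C=C/C(=O)OCC | intermediate
11 | (2E,4E,6E,8R)-6,8-dimethyldeca-2,4,6-trien-1-ol | CC[C@@H](C)/C=C(C)/C=C/C=C/CO | intermediate
12 | (2E,4E,6E,8R)-6,8-dimethyldeca-2,4,6-trienal | CC[C@@H](C)/C=C(C)/C=C/C=C/C=O | intermediate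
13 | (3E,5E,7E,9R)-7,9-dimethylundeca-3,5,7-trien-1-yne | CC[C@@H](C)/C=C(C)/C=C/C=C/C#C | intermediate
14 | 5-bromo-2,4-dichloropyridine | Clc1cc(Cl)c(Br)cn1 | starting material
15 | 4-(benzyloxy)-5-bromo-2-chloropyridine | Clc1cc(OCc2ccccc2)c(Br)cn1 | intermediate
16 | 4-(benzyloxy)-5-bromo-2-chloropyridine 1-oxide | [O-][n+]1cc(Br)c(OCc2ccccc2)cc1Cl | intermediate
17 | 4-(benzyloxy)-5-bromo-1-hydroxypyridin-2(1H)-one | O=c1cc(OCc2ccccc2)c(Br)cn1O | intermediate
18 | 4-(benzyloxy)-5-bromo-1-{[2-(trimethylsilyl)ethoxy]methoxy}pyridin-2(1H)-one | O=c1cc(OCc2ccccc2)c(Br)cn1OCOCC[Si](C)(C)C | intermediate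
19 | [4-(tert-butyldimethylsilyloxy)phenyl]boronic acid | CC(C)(C)[Si](C)(C)Oc1ccc(B(O)O)cc1 | starting material
20 | 4-(benzyloxy)-5-[4-(tert-butyldimethylsilyloxy)phenyl]-1-{[2-(trimethylsilyl)ethoxy]methoxy}pyridin-2(1H)-one | O=c1cc(OCc2ccccc2)c(-c2ccc(O[Si](C)(C)C(C)(C)C)cc2)cn1OCOCC[Si](C)(C)C | intermediate
21 | 5-[4-(tert-butyldimethylsilyloxy)phenyl]-4-hydroxy-1-{[2-(trimethylsilyl)ethoxy]methoxy}pyridin-2(1H)-one | O=c1cc(O)c(-c2ccc(O[Si](C)(C)C(C)(C)C)cc2)cn1OCOCC[Si](C)(C)C | intermediate
22 | (3Z)-5-[4-(tert-butyldimethylsilyloxy)phenyl]-3-[(dimethylamino)methylidene]-1-{[2-(trimethylsilyl)ethoxy]methoxy}pyridine-2,4(1H,3H)-dione | CN(C)/C=C1/C(=O)C(-c2ccc(O[Si](C)(C)C(C)(C)C)cc2)=CN(OCOCC[Si](C)(C)C)C1=O | intermediate (not isolated)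
23 | 5-[4-(tert-butyldimethylsilyloxy)phenyl]-4-hydroxy-2-oxo-1-{[2-(trimethylsilyl)ethoxy]methoxy}-1,2-dihydropyridine-3-carbaldehyde | O=Cc1c(O)c(-c2ccc(O[Si](C)(C)C(C)(C)C)cc2)cn(OCOCC[Si](C)(C)C)c1=O | intermediate
24 | 5-[4-(tert-butyldimethylsilyloxy)phenyl]-3-[(2E,4E,6E,8E,10R)-8,10-dimethyldodeca-2,4,6,8-tetraenoyl]-4-hydroxy-1-{[2-(trimethylsilyl)ethoxy]methoxy}pyridin-2(1H)-one | CC[C@@H](C)/C=C(C)/C=C/C=C/C=C/C(=O)c1c(O)c(-c2ccc(O[Si](C)(C)C(C)(C)C)cc2)cn(OCOCC[Si](C)(C)C)c1=O | intermediate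
25 | 1,4-dihydroxy-5-(4-hydroxyphenyl)-3-[(2E,4E,6E,8E,10R)-8,10-dimethyldodeca-2,4,6,8-tetraenoyl]pyridin-2(1H)-one | CC[C@@H](C)/C=C(C)/C=C/C=C/C=C/C(=O)c1c(O)c(-c2ccc(O)cc2)cn(O)c1=O | target

**Step count and risks**

Total steps: 17. Longest linear sequence: 10 steps (1–8, 16, 17); the pyridone branch (9–15) joins at step 16.

Steps most likely to fail:

1. Step 16 (Proposed new method). What may go wrong: insertion of the alkyne in the opposite sense, so that the acyl group is delivered to the internal carbon; decarbonylation of the acyl–rhodium hydride; or loss of the alkyne to rhodium-mediated oligomerisation before hydroacylation turns over. Fallback by known chemistry, setting out from 23 and 13 and rejoining the route at 25: 23 is capped at O4 with SEMCl/iPr2NEt to give 5-[4-(tert-butyldimethylsilyloxy)phenyl]-2-oxo-1,4-bis{[2-(trimethylsilyl)ethoxy]methoxy}-1,2-dihydropyridine-3-carbaldehyde F1, whose formyl group is then a normal electrophile. Trienyne 13 is hydrozirconated with Schwartz's reagent (CH2Cl2, rt) to chlorobis(cyclopentadienyl)[(1E,3E,5E,7E,9R)-7,9-dimethylundeca-1,3,5,7-tetraen-1-yl]zirconium F2, which is transmetalated with Me2Zn at −65 °C to methyl[(1E,3E,5E,7E,9R)-7,9-dimethylundeca-1,3,5,7-tetraen-1-yl]zinc F3. Addition of F3 to F1 should give 5-[4-(tert-butyldimethylsilyloxy)phenyl]-3-[(2E,4E,6E,8E,10R)-1-hydroxy-8,10-dimethyldodeca-2,4,6,8-tetraen-1-yl]-1,4-bis{[2-(trimethylsilyl)ethoxy]methoxy}pyridin-2(1H)-one F4 as both carbinol epimers. MnO2 oxidation of F4 gives 5-[4-(tert-butyldimethylsilyloxy)phenyl]-3-[(2E,4E,6E,8E,10R)-8,10-dimethyldodeca-2,4,6,8-tetraenoyl]-1,4-bis{[2-(trimethylsilyl)ethoxy]methoxy}pyridin-2(1H)-one F5, and TBAF/THF then removes all three masks to give 25.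

2. Step 17. What may go wrong: degradation of the polyenone under basic fluoride (geometric isomerisation or conjugate addition), electrophilic attack of the released formaldehyde on the phenolate, or incomplete fragmentation of the N–O acetal. Fallback, setting out from 24 and rejoining at 25: the one-pot fluoride fragmentation is replaced by two separate non-basic cleavages of different mechanism through an isolated intermediate. KHF2 in MeOH at rt removes only the phenolic silyl ether to give 4-hydroxy-5-(4-hydroxyphenyl)-3-[(2E,4E,6E,8E,10R)-8,10-dimethyldodeca-2,4,6,8-tetraenoyl]-1-{[2-(trimethylsilyl)ethoxy]methoxy}pyridin-2(1H)-one F6. The N–O acetal of F6 is then cleaved by Lewis-acid chelation with MgBr2·OEt2 in Et2O/MeNO2 at rt, giving 25.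

3. Step 15. What may go wrong: O-methylation of the acidic 4-hydroxyl by the amide acetal instead of attack at C3, or retro-Claisen loss of the formyl group during hydrolysis of the enaminone. Fallback, setting out from 21 and rejoining at 23: electrophilic iodination at C3 with NIS in MeCN at 0 °C gives 5-[4-(tert-butyldimethylsilyloxy)phenyl]-4-hydroxy-3-iodo-1-{[2-(trimethylsilyl)ethoxy]methoxy}pyridin-2(1H)-one F7. Palladium-catalysed reductive carbonylation of F7 (Pd(dppp)Cl2, CO 1 atm, Et3SiH, Na2CO3, DMF, 60 °C) converts C–I into the formyl group of 23.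

**Further compounds**

F1 | step 16 | 5-[4-(tert-butyldimethylsilyloxy)phenyl]-2-oxo-1,4-bis{[2-(trimethylsilyl)ethoxy]methoxy}-1,2-dihydropyridine-3-carbaldehyde | O=Cc1c(OCOCC[Si](C)(C)C)c(-c2ccc(O[Si](C)(C)C(C)(C)C)cc2)cn(OCOCC[Si](C)(C)C)c1=O
F2 | step 16 | chlorobis(cyclopentadienyl)[(1E,3E,5E,7E,9R)-7,9-dimethylundeca-1,3,5,7-tetraen-1-yl]zirconium | CC[C@@H](C)/C=C(C)/C=C/C=C/C=C/[Zr](Cl)(C1C=CC=C1)C1C=CC=C1
F3 | step 16 | methyl[(1E,3E,5E,7E,9R)-7,9-dimethylundeca-1,3,5,7-tetraen-1-yl]zinc | CC[C@@H](C)/C=C(C)/C=C/C=C/C=C/[Zn]C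
F4 | step 16 | 5-[4-(tert-butyldimethylsilyloxy)phenyl]-3-[(2E,4E,6E,8E,10R)-1-hydroxy-8,10-dimethyldodeca-2,4,6,8-tetraen-1-yl]-1,4-bis{[2-(trimethylsilyl)ethoxy]methoxy}pyridin-2(1H)-one (both carbinol epimers) | CC[C@@H](C)/C=C(C)/C=C/C=C/C=C/C(O)c1c(OCOCC[Si](C)(C)C)c(-c2ccc(O[Si](C)(C)C(C)(C)C)cc2)cn(OCOCC[Si](C)(C)C)c1=O
F5 | step 16 | 5-[4-(tert-butyldimethylsilyloxy)phenyl]-3-[(2E,4E,6E,8E,10R)-8,10-dimethyldodeca-2,4,6,8-tetraenoyl]-1,4-bis{[2-(trimethylsilyl)ethoxy]methoxy}pyridin-2(1H)-one | CC[C@@H](C)/C=C(C)/C=C/C=C/C=C/C(=O)c1c(OCOCC[Si](C)(C)C)c(-c2ccc(O[Si](C)(C)C(C)(C)C)cc2)cn(OCOCC[Si](C)(C)C)c1=O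
F6 | step 17 | 4-hydroxy-5-(4-hydroxyphenyl)-3-[(2E,4E,6E,8E,10R)-8,10-dimethyldodeca-2,4,6,8-tetraenoyl]-1-{[2-(trimethylsilyl)ethoxy]methoxy}pyridin-2(1H)-one | CC[C@@H](C)/C=C(C)/C=C/C=C/C=C/C(=O)c1c(O)c(-c2ccc(O)cc2)cn(OCOCC[Si](C)(C)C)c1=O
F7 | step 15 | 5-[4-(tert-butyldimethylsilyloxy)phenyl]-4-hydroxy-3-iodo-1-{[2-(trimethylsilyl)ethoxy]methoxy}pyridin-2(1H)-one | O=c1c(I)c(O)c(-c2ccc(O[Si](C)(C)C(C)(C)C)cc2)cn1OCOCC[Si](C)(C)C
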